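**Plan**

- Retrosynthesis: the C9–O silyl group and the C5' enol ether are adjusted last. The cyclohexadienone ring is then cut at the spiro-carbon–aryl bond (C5–C4a) and the ring CH next to the spiro carbon (C2') is excised. This leads back to a 2-methoxy-3-alkylcyclopentenone ketal carrying the aryl carbinol chain, which is cut at C6–C(ring) (Negishi) and C9–aryl (Grignard).
- Forward: the five-membered ring (from cyclopentane-1,2-dione), the C4 chain (from a methyl-butyrolactone) and the trimethoxyphenyl unit are joined. One operation then inserts a carbon into the five-membered ring to make the six-membered ring, closes the seven-membered ring and creates the spiro quaternary carbon. The second enol ether is installed afterwards.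
- Enabling feature: in the dienone the spiro carbon is bonded to CH=C(OMe), so it is the far terminus of a 1-methoxyallyl cation. That cation is what results when one carbon is inserted into the C(OMe)=C(alkyl) bond of a cyclopentene, and the electron-rich aryl ring four atoms away can capture it. The dienone ring is symmetric about its C1'···C4' axis, so the spiro carbon is not a stereocentre and the unsymmetrical intermediates converge.
- Stereochemistry: C7 comes from the chiral-pool lactone, C8 from trans-selective enolate methylation of that lactone, and C9 from Felkin–Anh addition of the aryl Grignard to the α-methyl aldehyde. None of the three is touched afterwards.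

Key step: step 10

Remark: locants follow 6,7,8,9-tetrahydrospiro[benzo[7]annulene-5,1'-cyclohexane] (spiro C5 = C1', CH2 = C6, CHMe = C7 and C8, CHOH = C9); lactone 4 is assumed to be purchasable as the single (S) enantiomer.

**Route**

Step 1
Reactants: 1 cyclopentane-1,2-dione
Product: 2 3-bromo-2-hydroxycyclopent-2-en-1-one
Conditions: NBS (1.0 equiv), CH2Cl2, 0 °C → rt
Reagents that add atoms: N-bromosuccinimide, O=C1CCC(=O)N1Br
Why: Electrophilic bromination of the enol (diosphenol) tautomer at its nucleophilic C3, followed by re-enolisation toward the brominated carbon, should give the 3-bromo diosphenol (α-halogenation of an enolised 1,2-dione).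

Step 2
Reactants: 2 3-bromo-2-hydroxycyclopent-2-en-1-one
Product: 3 3-bromo-2-methoxycyclopent-2-en-1-one
Conditions: MeI, K2CO3, acetone, rt
Reagents that add atoms: iodomethane, CI
Why: The acidic enol OH is O-alkylated under Williamson conditions, which fixes the enol ether on the carbon that becomes C3' and leaves a β-bromo enone for cross-coupling.

Step 3
Reactants: 4 (S)-4-methyldihydrofuran-2(3H)-one
Product: 5 (3S,4S)-3,4-dimethyldihydrofuran-2(3H)-one (trans)
Conditions: LDA, THF, −78 °C; MeI, −78 → −40 °C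
Reagents that add atoms: iodomethane, CI
Why: Alkylation of the lactone lithium enolate occurs on the ring face opposite to the C4 methyl group (1,2-induction in a five-membered enolate), so the trans lactone and with it the C8 centre should result.

Step 4
Reactants: 5 (3S,4S)-3,4-dimethyldihydrofuran-2(3H)-one
Product: 6 methyl (2S,3S)-4-iodo-2,3-dimethylbutanoate
Conditions: TMSI (1.3 equiv), CH2Cl2, rt; then MeOH, rt
Reagents that add atoms: iodotrimethylsilane, C[Si](C)(C)I; methanol, CO
Why: Silylation of the lactone carbonyl oxygen and SN2 attack of iodide at the O–CH2 carbon open the ring to the silyl 4-iodo ester, which methanol and the HI formed convert into the methyl ester (iodosilane lactone cleavage, Fischer esterification) without touching either stereocentre.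

Step 5
Reactants: 6 methyl (2S,3S)-4-iodo-2,3-dimethylbutanoate; 3 3-bromo-2-methoxycyclopent-2-en-1-one
Product: 8 methyl (2S,3R)-4-(2-methoxy-3-oxocyclopent-1-en-1-yl)-2,3-dimethylbutanoate, via alkylzinc iodide 7 (not isolated)
Conditions: Zn dust (activated with 1,2-dibromoethane/TMSCl), LiCl, THF, 35 °C; then 3, Pd(dppf)Cl2 (3 mol %), THF, rt → 45 °C
Reagents that add atoms: none
Why: Zinc inserts into the primary C–I bond in the presence of the ester, and the alkylzinc couples with the activated β-bromo enone in a Negishi sp3–sp2 coupling, a combination known for 3-bromo-2-oxycyclopentenones.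

Step 6
Reactants: 8 methyl (2S,3R)-4-(2-methoxy-3-oxocyclopent-1-en-1-yl)-2,3-dimethylbutanoate
Product: 9 methyl (2S,3R)-4-(6-methoxy-1,4-dioxaspiro[4.4]non-6-en-7-yl)-2,3-dimethylbutanoate
Conditions: TMSOCH2CH2OTMS (2 equiv), TMSOTf (5 mol %), CH2Cl2, −78 → −30 °C; pyridine quench
Reagents that add atoms: 1,2-bis(trimethylsilyloxy)ethane, C[Si](C)(C)OCCO[Si](C)(C)C
Why: Silyl-transfer ketalisation at low temperature protects the ketone without moving the double bond and takes the enol-ether alkene out of conjugation, so that it is electron-rich for step 10.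

Step 7
Reactants: 9 methyl (2S,3R)-4-(6-methoxy-1,4-dioxaspiro[4.4]non-6-en-7-yl)-2,3-dimethylbutanoate
Product: 10 (2S,3R)-4-(6-methoxy-1,4-dioxaspiro[4.4]non-6-en-7-yl)-2,3-dimethylbutanal
Conditions: DIBAL-H (1.1 equiv), CH2Cl2, −78 °C; MeOH, aq. Rochelle salt
Reagents that add atoms: none
Why: At −78 °C the tetrahedral aluminium hemiacetal of the α-branched ester is stable, so partial reduction should stop at the aldehyde, which is used at once to avoid α-epimerisation.

Step 8
Reactants: 10 (2S,3R)-4-(6-methoxy-1,4-dioxaspiro[4.4]non-6-en-7-yl)-2,3-dimethylbutanal; 11 5-bromo-1,2,3-trimethoxybenzene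
Product: 13 (1R,2S,3R)-4-(6-methoxy-1,4-dioxaspiro[4.4]non-6-en-7-yl)-2,3-dimethyl-1-(3,4,5-trimethoxyphenyl)butan-1-ol, via (3,4,5-trimethoxyphenyl)magnesium bromide 12 (not isolated)
Conditions: Mg, THF (11 → 12); then 10, THF, −78 → −40 °C; H2O
Reagents that add atoms: none
Why: Grignard addition under Felkin–Anh control (attack anti to the large C3 substituent and past the α-hydrogen) should place the new hydroxyl syn to the C2 methyl group, which is the (1R) configuration, i.e. C9 of the target.

Step 9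
Reactants: 13 (1R,2S,3R)-4-(6-methoxy-1,4-dioxaspiro[4.4]non-6-en-7-yl)-2,3-dimethyl-1-(3,4,5-trimethoxyphenyl)butan-1-ol
Product: 14 [(1R,2S,3R)-4-(6-methoxy-1,4-dioxaspiro[4.4]non-6-en-7-yl)-2,3-dimethyl-1-(3,4,5-trimethoxyphenyl)butoxy]tri(propan-2-yl)silane
Conditions: TIPSOTf, 2,6-lutidine, CH2Cl2, −78 → −20 °C
Reagents that add atoms: triisopropylsilyl trifluoromethanesulfonate, CC(C)[Si](C(C)C)(C(C)C)OS(=O)(=O)C(F)(F)F
Why: Silylation of the secondary alcohol with a silyl triflate and a hindered base is fast at low temperature in the presence of ketal and enol ether, and the bulky silyl group keeps this oxygen from acting as a nucleophile in step 10.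

Step 10
Reactants: 14 [(1R,2S,3R)-4-(6-methoxy-1,4-dioxaspiro[4.4]non-6-en-7-yl)-2,3-dimethyl-1-(3,4,5-trimethoxyphenyl)butoxy]tri(propan-2-yl)silane
Product: 17 (7R,8S,9R)-2'-bromo-2,3,4,3'-tetramethoxy-7,8-dimethyl-9-[tri(propan-2-yl)silyloxy]-6,7,8,9-tetrahydrospiro[benzo[7]annulene-5,1'-cyclohex-2'-en]-4'-one ethylene ketal (both C5 epimers), via dibromocyclopropane 15 (not isolated), via bromoallyl cation 16 (not isolated)
Conditions: CHBr3 (2.5 equiv), KOtBu (2.5 equiv), pentane–toluene, −30 °C; cold filtration; then AgBF4 (1.5 equiv), 2,6-di-tert-butyl-4-methylpyridine (2 equiv), HFIP–CH2Cl2, −40 → 0 °C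
Reagents that add atoms: bromoform, BrC(Br)Br
Why: Proposed new method: dibromocarbene adds [2+1] to the only electron-rich alkene, the tetrasubstituted enol-ether C(OMe)=C(alkyl) bond of the cyclopentene, and the resulting 1-methoxy-6,6-dibromobicyclo[3.1.0]hexane 15 loses its endo bromide (Ag+ assisted) with concerted disrotatory 2π-electrocyclic cleavage of the ring-fusion bond, so that the five-membered ring becomes the six-membered 2-bromo-1-methoxyallyl (vinylogous oxocarbenium) cation 16 with the new carbon between the methoxy carbon and the alkyl-bearing carbon. The tertiary terminus of 16 is then attacked by the tethered trimethoxyphenyl ring at the position ortho to the benzylic carbon (Friedel–Crafts alkylation), and loss of the arene proton to the hindered pyridine gives 17. The closest known reaction type is the silver-promoted electrocyclic ring opening of gem-dihalocyclopropanes made from cyclic enol ethers (one-carbon ring expansion to 2-halo-enone derivatives, a Ciamician–Dennstedt-type carbon insertion) with capture of the haloallyl cation by a tethered heteroatom nucleophile; here a carbon nucleophile forms a quaternary centre, which is argued from the high nucleophilicity of the arene position (ortho and para to OMe), from the four-atom tether that gives the same ring closure onto a six-membered cation as phenol-oxidation routes to such spiro rings, and from HFIP/BF4−, which offer the cation no other nucleophile. The six-membered ring arises by ring expansion (cleavage of the shared cyclopropane bond), and the seven-membered ring by C–C bond formation between the allyl terminus (exo to the new ring) and the arene carbon. The only new stereocentre is the spiro carbon, which is not controlled and need not be, because it becomes non-stereogenic once the dienone ring is symmetric; the three existing centres are remote from the cationic carbons. The selectivity needed is C-capture over O-capture and over proton loss: the TIPS group shields the benzylic oxygen, the two free ortho positions of the arene are equivalent, and any diene formed by proton loss should be re-protonated by the pyridinium salt to the same cation.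

Step 11
Reactants: 17 (7R,8S,9R)-2'-bromo-2,3,4,3'-tetramethoxy-7,8-dimethyl-9-[tri(propan-2-yl)silyloxy]-6,7,8,9-tetrahydrospiro[benzo[7]annulene-5,1'-cyclohex-2'-en]-4'-one ethylene ketal
Product: 19 (7R,8S,9R)-2,3,4,3'-tetramethoxy-7,8-dimethyl-9-[tri(propan-2-yl)silyloxy]-6,7,8,9-tetrahydrospiro[benzo[7]annulene-5,1'-cyclohex-2'-en]-4'-one ethylene ketal (both C5 epimers), via vinyllithium 18 (not isolated)
Conditions: t-BuLi (2.1 equiv), THF, −78 °C; MeOH
Reagents that add atoms: none
Why: Bromine–lithium exchange of the vinyl bromide followed by protonation replaces Br by H on the same sp2 carbon; the vinyllithium cannot β-eliminate methoxide within a six-membered ring.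

Step 12
Reactants: 19 (7R,8S,9R)-2,3,4,3'-tetramethoxy-7,8-dimethyl-9-[tri(propan-2-yl)silyloxy]-6,7,8,9-tetrahydrospiro[benzo[7]annulene-5,1'-cyclohex-2'-en]-4'-one ethylene ketal
Product: 20 (7R,8S,9R)-2,3,4,3'-tetramethoxy-7,8-dimethyl-9-[tri(propan-2-yl)silyloxy]-6,7,8,9-tetrahydrospiro[benzo[7]annulene-5,1'-cyclohex-2'-en]-4'-one (both C5 epimers)
Conditions: PPTS (0.2 equiv), acetone–H2O, rt
Reagents that add atoms: water, O
Why: Mild acid-catalysed hydrolysis should remove the allylic dioxolane, whose ionisation is assisted by the adjacent double bond, while C-protonation of the enol ether is retarded by the neighbouring ketal carbon and the 2-methoxy enone formed is stable (selective ketal hydrolysis).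

Step 13
Reactants: 20 (7R,8S,9R)-2,3,4,3'-tetramethoxy-7,8-dimethyl-9-[tri(propan-2-yl)silyloxy]-6,7,8,9-tetrahydrospiro[benzo[7]annulene-5,1'-cyclohex-2'-en]-4'-one
Product: 22 (7R,8S,9R)-2,3,4,3',5'-pentamethoxy-7,8-dimethyl-9-[tri(propan-2-yl)silyloxy]-6,7,8,9-tetrahydrospiro[benzo[7]annulene-5,1'-cyclohexa-2',5'-dien]-4'-one, via diosphenol 21 (not isolated)
Conditions: KOtBu (3 equiv), O2 (1 atm), THF–t-BuOH, −20 °C; Ar purge; Me2SO4, 0 °C
Reagents that add atoms: dioxygen, O=O; dimethyl sulfate, COS(=O)(=O)OC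
Why: The only enolisable position (C5') is oxygenated by O2 via the potassium enolate, the α-hydroperoxide is dehydrated by base (Kornblum–DeLaMare type) to the 1,2-dione, which can enolise only toward C6', and the diosphenolate is O-methylated in the same flask; the ring thereby becomes symmetric and C5 ceases to be a stereocentre.

Step 14
Reactants: 22 (7R,8S,9R)-2,3,4,3',5'-pentamethoxy-7,8-dimethyl-9-[tri(propan-2-yl)silyloxy]-6,7,8,9-tetrahydrospiro[benzo[7]annulene-5,1'-cyclohexa-2',5'-dien]-4'-one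
Product: 23 (7R,8S,9R)-9-hydroxy-2,3,4,3',5'-pentamethoxy-7,8-dimethyl-6,7,8,9-tetrahydrospiro[benzo[7]annulene-5,1'-cyclohexa-2',5'-dien]-4'-one
Conditions: TBAF, THF, 0 °C → rt
Reagents that add atoms: none
Why: Fluoride cleaves the Si–O bond (desilylation) under conditions that should leave the dienone, the enol ethers and the three stereocentres untouched.

**Compound list**

1 | cyclopentane-1,2-dione | O=C1CCCC1=O | starting material
2 | 3-bromo-2-hydroxycyclopent-2-en-1-one | O=C1CCC(Br)=C1O | intermediate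
3 | 3-bromo-2-methoxycyclopent-2-en-1-one | COC1=C(Br)CCC1=O | intermediate
4 | (S)-4-methyldihydrofuran-2(3H)-one | O1C[C@@H](C)CC1=O | starting material
5 | (3S,4S)-3,4-dimethyldihydrofuran-2(3H)-one | O1C[C@@H](C)[C@H](C)C1=O | intermediate
6 | methyl (2S,3S)-4-iodo-2,3-dimethylbutanoate | IC[C@@H](C)[C@H](C)C(=O)OC | intermediate
7 | [(2S,3S)-4-methoxy-2,3-dimethyl-4-oxobutyl]zinc iodide | I[Zn]C[C@@H](C)[C@H](C)C(=O)OC | intermediate
8 | methyl (2S,3R)-4-(2-methoxy-3-oxocyclopent-1-en-1-yl)-2,3-dimethylbutanoate | COC1=C(C[C@@H](C)[C@H](C)C(=O)OC)CCC1=O | intermediate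
9 | methyl (2S,3R)-4-(6-methoxy-1,4-dioxaspiro[4.4]non-6-en-7-yl)-2,3-dimethylbutanoate | COC1=C(C[C@@H](C)[C@H](C)C(=O)OC)CCC12OCCO2 | intermediate
10 | (2S,3R)-4-(6-methoxy-1,4-dioxaspiro[4.4]non-6-en-7-yl)-2,3-dimethylbutanal | COC1=C(C[C@@H](C)[C@H](C)C=O)CCC12OCCO2 | intermediate
11 | 5-bromo-1,2,3-trimethoxybenzene | COc1cc(Br)cc(OC)c1OC | starting material
12 | (3,4,5-trimethoxyphenyl)magnesium bromide | COc1cc([Mg]Br)cc(OC)c1OC | intermediate
13 | (1R,2S,3R)-4-(6-methoxy-1,4-dioxaspiro[4.4]non-6-en-7-yl)-2,3-dimethyl-1-(3,4,5-trimethoxyphenyl)butan-1-ol | COC1=C(C[C@@H](C)[C@H](C)[C@@H](O)c3cc(OC)c(OC)c(OC)c3)CCC12OCCO2 | intermediate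
14 | [(1R,2S,3R)-4-(6-methoxy-1,4-dioxaspiro[4.4]non-6-en-7-yl)-2,3-dimethyl-1-(3,4,5-trimethoxyphenyl)butoxy]tri(propan-2-yl)silane | COC1=C(C[C@@H](C)[C@H](C)[C@@H](O[Si](C(C)C)(C(C)C)C(C)C)c3cc(OC)c(OC)c(OC)c3)CCC12OCCO2 | intermediate
15 | 6,6-dibromo-1-methoxy-5-[(2R,3S,4R)-2,3-dimethyl-4-[tri(propan-2-yl)silyloxy]-4-(3,4,5-trimethoxyphenyl)butyl]bicyclo[3.1.0]hexan-2-one ethylene ketal (both ring-fusion diastereomers) | COC12C(Br)(Br)C1(C[C@@H](C)[C@H](C)[C@@H](O[Si](C(C)C)(C(C)C)C(C)C)c4cc(OC)c(OC)c(OC)c4)CCC23OCCO3 | intermediate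
16 | 2-bromo-1-methoxy-3-[(2R,3S,4R)-2,3-dimethyl-4-[tri(propan-2-yl)silyloxy]-4-(3,4,5-trimethoxyphenyl)butyl]-6,6-(ethylenedioxy)cyclohex-2-en-1-ylium tetrafluoroborate | C[O+]=C1C(Br)=C(C[C@@H](C)[C@H](C)[C@@H](O[Si](C(C)C)(C(C)C)C(C)C)c4cc(OC)c(OC)c(OC)c4)CCC12OCCO2.F[B-](F)(F)F | intermediate
17 | (7R,8S,9R)-2'-bromo-2,3,4,3'-tetramethoxy-7,8-dimethyl-9-[tri(propan-2-yl)silyloxy]-6,7,8,9-tetrahydrospiro[benzo[7]annulene-5,1'-cyclohex-2'-en]-4'-one ethylene ketal | COC1=C(Br)C2(CCC13OCCO3)C[C@@H](C)[C@H](C)[C@@H](O[Si](C(C)C)(C(C)C)C(C)C)c4cc(OC)c(OC)c(OC)c42 | intermediate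
18 | 2'-lithio analogue of 17 (vinyllithium) | COC1=C([Li])C2(CCC13OCCO3)C[C@@H](C)[C@H](C)[C@@H](O[Si](C(C)C)(C(C)C)C(C)C)c4cc(OC)c(OC)c(OC)c42 | intermediate
19 | (7R,8S,9R)-2,3,4,3'-tetramethoxy-7,8-dimethyl-9-[tri(propan-2-yl)silyloxy]-6,7,8,9-tetrahydrospiro[benzo[7]annulene-5,1'-cyclohex-2'-en]-4'-one ethylene ketal | COC1=CC2(CCC13OCCO3)C[C@@H](C)[C@H](C)[C@@H](O[Si](C(C)C)(C(C)C)C(C)C)c4cc(OC)c(OC)c(OC)c42 | intermediate
20 | (7R,8S,9R)-2,3,4,3'-tetramethoxy-7,8-dimethyl-9-[tri(propan-2-yl)silyloxy]-6,7,8,9-tetrahydrospiro[benzo[7]annulene-5,1'-cyclohex-2'-en]-4'-one | COC1=CC2(CCC1=O)C[C@@H](C)[C@H](C)[C@@H](O[Si](C(C)C)(C(C)C)C(C)C)c4cc(OC)c(OC)c(OC)c42 | intermediate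
21 | (7R,8S,9R)-3'-hydroxy-2,3,4,5'-tetramethoxy-7,8-dimethyl-9-[tri(propan-2-yl)silyloxy]-6,7,8,9-tetrahydrospiro[benzo[7]annulene-5,1'-cyclohexa-2',5'-dien]-4'-one (present as its potassium salt) | COC1=CC2(C=C(O)C1=O)C[C@@H](C)[C@H](C)[C@@H](O[Si](C(C)C)(C(C)C)C(C)C)c4cc(OC)c(OC)c(OC)c42 | intermediate
22 | (7R,8S,9R)-2,3,4,3',5'-pentamethoxy-7,8-dimethyl-9-[tri(propan-2-yl)silyloxy]-6,7,8,9-tetrahydrospiro[benzo[7]annulene-5,1'-cyclohexa-2',5'-dien]-4'-one | COC1=CC2(C=C(OC)C1=O)C[C@@H](C)[C@H](C)[C@@H](O[Si](C(C)C)(C(C)C)C(C)C)c4cc(OC)c(OC)c(OC)c42 | intermediate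
23 | (7R,8S,9R)-9-hydroxy-2,3,4,3',5'-pentamethoxy-7,8-dimethyl-6,7,8,9-tetrahydrospiro[benzo[7]annulene-5,1'-cyclohexa-2',5'-dien]-4'-one | COC1=CC2(C=C(OC)C1=O)C[C@@H](C)[C@H](C)[C@@H](O)c1cc(OC)c(OC)c(OC)c12 | target

**Step count and risks**

Total step count: 14. Longest linear sequence: 12 steps (steps 3–14, from lactone 4).

Steps most likely to fail:

1. Step 10 (Proposed new method). The carbene may add sluggishly to the hindered tetrasubstituted enol ether. The ring-expanded cation may also lose a proton, be O-demethylated or be hydrolysed on work-up before the seven-membered ring closes on a quaternary carbon. The fallback uses known chemistry, sets out from zinc reagent 7 and returns at 22. Commercial 4-bromo-2,6-dimethoxyphenol would be benzylated (BnBr, K2CO3) to 2-(benzyloxy)-5-bromo-1,3-dimethoxybenzene F1. Negishi coupling of 7 with F1 should give methyl (2S,3R)-4-[4-(benzyloxy)-3,5-dimethoxyphenyl]-2,3-dimethylbutanoate F2. DIBAL-H reduction would give (2S,3R)-4-[4-(benzyloxy)-3,5-dimethoxyphenyl]-2,3-dimethylbutanal F3. Felkin–Anh addition of Grignard reagent 12 would give (1R,2S,3R)-4-[4-(benzyloxy)-3,5-dimethoxyphenyl]-2,3-dimethyl-1-(3,4,5-trimethoxyphenyl)butan-1-ol F4, and TIPSOTf/2,6-lutidine its tri(propan-2-yl)silyl ether F5. Hydrogenolysis (H2, Pd/C) would free 4-[(2R,3S,4R)-2,3-dimethyl-4-[tri(propan-2-yl)silyloxy]-4-(3,4,5-trimethoxyphenyl)butyl]-2,6-dimethoxyphenol F6. Oxidation of F6 with PhI(OCOCF3)2 in trifluoroethanol (phenol dearomatisation with para-spirocyclisation by the trimethoxyphenyl ring) should give 22 directly, and step 14 follows.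

2. Step 8. Facial selectivity in the aryl addition may be poor (Felkin against anti-Felkin), and aldehyde 10 may partly epimerise at its α-carbon. The fallback sets out from 13 as its mixture with the C1 epimer and returns at 13. Dess–Martin oxidation would give (2S,3R)-4-(6-methoxy-1,4-dioxaspiro[4.4]non-6-en-7-yl)-2,3-dimethyl-1-(3,4,5-trimethoxyphenyl)butan-1-one F7. Reagent-controlled CBS reduction of this aryl ketone (Me-CBS catalyst as the single enantiomer that sets C1 as required, BH3·SMe2) should then return the (1R) alcohol 13.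

3. Step 13. The diosphenolate may be over-oxidised with C–C cleavage, or the hydroperoxide may not eliminate cleanly. The fallback sets out from 20 and returns at 22. The lithium enolate (LiHMDS, THF, −78 °C) would be hydroxylated with 2-(phenylsulfonyl)-3-phenyloxaziridine to (7R,8S,9R)-5'-hydroxy-2,3,4,3'-tetramethoxy-7,8-dimethyl-9-[tri(propan-2-yl)silyloxy]-6,7,8,9-tetrahydrospiro[benzo[7]annulene-5,1'-cyclohex-2'-en]-4'-one F8. Dess–Martin oxidation of F8 would give diosphenol 21, now isolated, and Me2SO4/K2CO3 would give 22.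

Further compounds
F1 | step 10 | 2-(benzyloxy)-5-bromo-1,3-dimethoxybenzene | COc1cc(Br)cc(OC)c1OCc1ccccc1
F2 | step 10 | methyl (2S,3R)-4-[4-(benzyloxy)-3,5-dimethoxyphenyl]-2,3-dimethylbutanoate | COc1cc(C[C@@H](C)[C@H](C)C(=O)OC)cc(OC)c1OCc1ccccc1
F3 | step 10 | (2S,3R)-4-[4-(benzyloxy)-3,5-dimethoxyphenyl]-2,3-dimethylbutanal | COc1cc(C[C@@H](C)[C@H](C)C=O)cc(OC)c1OCc1ccccc1
F4 | step 10 | (1R,2S,3R)-4-[4-(benzyloxy)-3,5-dimethoxyphenyl]-2,3-dimethyl-1-(3,4,5-trimethoxyphenyl)butan-1-ol | COc1cc(C[C@@H](C)[C@H](C)[C@@H](O)c2cc(OC)c(OC)c(OC)c2)cc(OC)c1OCc1ccccc1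
F5 | step 10 | [(1R,2S,3R)-4-[4-(benzyloxy)-3,5-dimethoxyphenyl]-2,3-dimethyl-1-(3,4,5-trimethoxyphenyl)butoxy]tri(propan-2-yl)silane | COc1cc(C[C@@H](C)[C@H](C)[C@@H](O[Si](C(C)C)(C(C)C)C(C)C)c2cc(OC)c(OC)c(OC)c2)cc(OC)c1OCc1ccccc1
F6 | step 10 | 4-[(2R,3S,4R)-2,3-dimethyl-4-[tri(propan-2-yl)silyloxy]-4-(3,4,5-trimethoxyphenyl)butyl]-2,6-dimethoxyphenol | COc1cc(C[C@@H](C)[C@H](C)[C@@H](O[Si](C(C)C)(C(C)C)C(C)C)c2cc(OC)c(OC)c(OC)c2)cc(OC)c1O
F7 | step 8 | (2S,3R)-4-(6-methoxy-1,4-dioxaspiro[4.4]non-6-en-7-yl)-2,3-dimethyl-1-(3,4,5-trimethoxyphenyl)butan-1-one | COC1=C(C[C@@H](C)[C@H](C)C(=O)c3cc(OC)c(OC)c(OC)c3)CCC12OCCO2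
F8 | step 13 | (7R,8S,9R)-5'-hydroxy-2,3,4,3'-tetramethoxy-7,8-dimethyl-9-[tri(propan-2-yl)silyloxy]-6,7,8,9-tetrahydrospiro[benzo[7]annulene-5,1'-cyclohex-2'-en]-4'-one | COC1=CC2(CC(O)C1=O)C[C@@H](C)[C@H](C)[C@@H](O[Si](C(C)C)(C(C)C)C(C)C)c4cc(OC)c(OC)c(OC)c42
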